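**Plan**

- Retrosynthesis (carotenoid numbering, primed atoms on the furanoid half): the two O–Si bonds are cut first, then C14–C15 together with C13–C20 (the methyl on C13). This gives the C18 diol-ring trienyne 16, AlMe3 26 and the C21 furanoid alkenyl iodide 25. Further back, C11=C12 and C6–C7 are cut in the diol half, and C15'=C15, C11'=C12', C7'=C8' and O–C8' in the furanoid half.
- Enabling feature: the chain atoms C12–C13(C20H3)=C14H–C15 form a methyl-branched trisubstituted (13E) alkene whose C14 is bonded to an sp2 carbon. This is what syn methylmetalation of a terminal C13≡C14 alkyne followed by alkenyl–alkenyl coupling delivers. The cyclohexane-1,2-diol ring (C1–C6) and the dihydrofuran ring (O–C5'–C6'=C7'–C8') fused to the second cyclohexane ring sit on separate partners and take no part.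
- Forward order: both six-membered rings come from β-cyclocitral 1 through one epoxy aldehyde 4. The diol half grows outward from the ring (C6–C7 by acetylide addition, C11=C12 by olefination). The furanoid half grows by two olefinations, its dihydrofuran ring is closed by epoxide–furanoid rearrangement, and the iodide is installed last. The halves are joined at C14–C15 and desilylated.
- Stereochemistry: C5 and C5' come from one Sharpless epoxidation. C6 comes from Felkin–Anh addition to the α-silyloxy ketone 8 (cis-diol). C8' is formed in the ring closure, where both epimers arise and the (8'R) one is separated. The E double bonds come from an (E)-enynol, trans-hydroalumination, phosphonate olefinations, Takai olefination, and syn carbometalation with stereoretentive coupling.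

Key step: step 19

Remark: positions are given in carotenoid numbering (unprimed for intermediates that serve both halves); compounds 9, 13 and 17 are assumed to be bought.

**Route**

Step 1
Reactants: 1 β-cyclocitral
Product: 2 β-cyclogeraniol
Conditions: NaBH4, MeOH, 0 °C
Reagents that add atoms: none
Why: Borohydride reduction of an aldehyde; the hindered tetrasubstituted enal should undergo clean 1,2-hydride addition and no stereocentre is formed.

Step 2
Reactants: 2 β-cyclogeraniol
Product: 3 epoxy alcohol [(1R,6R)-2,2,6-trimethyl-7-oxabicyclo[4.1.0]heptan-1-yl]methanol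
Conditions: Ti(OiPr)4 (0.2 equiv), D-(−)-diethyl tartrate (0.25 equiv), t-BuOOH, 4 Å molecular sieves, CH2Cl2, −20 °C
Reagents that add atoms: tert-butyl hydroperoxide, CC(C)(C)OO
Why: Sharpless asymmetric epoxidation of a tetrasubstituted primary allylic alcohol; the titanium tartrate complex should deliver oxygen to one face of C5=C6 and so set both epoxide carbons in one event, (5R,6R) in carotenoid numbering.

Step 3
Reactants: 3 epoxy alcohol
Product: 4 epoxy aldehyde (1S,6R)-2,2,6-trimethyl-7-oxabicyclo[4.1.0]heptane-1-carbaldehyde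
Conditions: (n-Pr4N)(RuO4) (5 mol%), N-methylmorpholine N-oxide, 4 Å molecular sieves, CH2Cl2, 23 °C
Reagents that add atoms: none
Why: Ley–Griffith oxidation of a primary alcohol under neutral conditions should spare the acid-sensitive tetrasubstituted epoxide, and the aldehyde has no α-hydrogen to epimerise.

Step 4
Reactants: 4 epoxy aldehyde
Product: 6 (1R)-1,3,3-trimethyl-2-methylidenecyclohexan-1-ol, via epoxy aldehyde hydrazone 5 (not isolated)
Conditions: N2H4·H2O (3 equiv), AcOH (cat.), MeOH, 0 → 23 °C
Reagents that add atoms: none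
Why: Wharton transposition of an α,β-epoxy carbonyl compound: the hydrazone 5 should open the C6–O bond and lose N2, leaving an exocyclic methylene at C6 and the tertiary C5–OH, whose C–O bond and (R) configuration are never broken.

Step 5
Reactants: 6 (1R)-1,3,3-trimethyl-2-methylidenecyclohexan-1-ol
Product: 7 triethylsilyl ether of 6
Conditions: Et3SiOTf, 2,6-lutidine, CH2Cl2, −78 → 0 °C
Reagents that add atoms: triethylsilyl trifluoromethanesulfonate, CC[Si](CC)(CC)OS(=O)(=O)C(F)(F)F
Why: O-silylation of a tertiary alcohol with a silyl triflate and a hindered base gives a non-chelating triethylsilyl ether that should survive organolithium, hydride and carbonate in methanol.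

Step 6
Reactants: 7 triethylsilyl ether of 6
Product: 8 (6R)-2,2,6-trimethyl-6-[(triethylsilyl)oxy]cyclohexan-1-one
Conditions: O3, CH2Cl2, −78 °C; then PPh3, −78 → 23 °C
Reagents that add atoms: ozone, [O-][O+]=O
Why: Ozonolysis of a 1,1-disubstituted alkene with reductive work-up should give the α-silyloxy ketone, whose quaternary C5 centre cannot epimerise.

Step 7
Reactants: 8 α-silyloxy ketone; 9 (E)-3-methylpent-2-en-4-yn-1-ol
Product: 10 propargylic diol (1R,2R)-1-[(3E)-5-hydroxy-3-methylpent-3-en-1-yn-1-yl]-2,6,6-trimethyl-2-[(triethylsilyl)oxy]cyclohexan-1-ol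
Conditions: 9, n-BuLi (2 equiv), THF, −78 → 0 °C; then 8, 0 → 23 °C; H2O
Reagents that add atoms: none
Why: 1,2-Addition of a lithium acetylide (the dilithio salt of 9) to a ketone without α-hydrogens; attack anti to the C5–OSiEt3 bond (Felkin–Anh control, the non-chelating silyl ether sitting axial to avoid a syn-diaxial methyl/methyl contact with the gem-dimethyl group) should place the alkynyl group trans to the silyloxy group and the new C6 hydroxyl cis to it.

Step 8
Reactants: 10 propargylic diol
Product: 11 dienediol (1S,2R)-1-[(1E,3E)-5-hydroxy-3-methylpenta-1,3-dien-1-yl]-2,6,6-trimethyl-2-[(triethylsilyl)oxy]cyclohexan-1-ol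
Conditions: NaAlH2(OCH2CH2OCH3)2, THF, 0 → 23 °C; aq. KNaC4H4O6
Reagents that add atoms: none
Why: Hydroxyl-directed trans-hydroalumination of a propargylic alcohol followed by protonolysis should reduce only the C7≡C8 triple bond next to the C6 alkoxide and give the (7E) alkene.

Step 9
Reactants: 11 dienediol
Product: 12 dienal (2E,4E)-5-{(1S,2R)-1-hydroxy-2,6,6-trimethyl-2-[(triethylsilyl)oxy]cyclohexyl}-3-methylpenta-2,4-dienal
Conditions: MnO2 (activated, excess), CH2Cl2, 23 °C
Reagents that add atoms: none
Why: Allylic oxidation with MnO2 is selective for the primary dienylic alcohol and should leave the tertiary C6 hydroxyl and the silyl ether alone.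

Step 10
Reactants: 12 dienal; 13 diethyl [3-(trimethylsilyl)prop-2-yn-1-yl]phosphonate
Product: 14 C-silylated trienyne (1S,2R)-2,6,6-trimethyl-1-[(1E,3E,5E)-3-methyl-8-(trimethylsilyl)octa-1,3,5-trien-7-yn-1-yl]-2-[(triethylsilyl)oxy]cyclohexan-1-ol
Conditions: 13, LiN(SiMe3)2 (2.2 equiv each), THF, −78 °C; then 12, −78 → 0 °C
Reagents that add atoms: none
Why: Horner–Wadsworth–Emmons olefination with a propargylic phosphonate should form C11=C12 mainly as the (E) isomer, the excess carbanion covering the free tertiary hydroxyl, and any (11Z) isomer is removed by chromatography.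

Step 11
Reactants: 14 C-silylated trienyne
Product: 15 terminal trienyne (1S,2R)-2,6,6-trimethyl-1-[(1E,3E,5E)-3-methylocta-1,3,5-trien-7-yn-1-yl]-2-[(triethylsilyl)oxy]cyclohexan-1-ol
Conditions: K2CO3 (0.2 equiv), MeOH/THF, 23 °C
Reagents that add atoms: none
Why: Base-mediated methanolysis of an alkynyl–silicon bond (protodesilylation) should free the terminal alkyne without cleaving the hindered tertiary triethylsilyl ether.

Step 12
Reactants: 15 terminal trienyne
Product: 16 (5R,6S)-C18 trienyne with C5–OSiEt3 and C6–OSiMe3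
Conditions: N-(trimethylsilyl)imidazole, DMF, 40 °C
Reagents that add atoms: N-(trimethylsilyl)imidazole, C[Si](C)(C)n1ccnc1
Why: O-silylation by silyl transfer from a silylimidazole is strong enough for the hindered tertiary allylic C6 hydroxyl, is neutral, and should not silylate the terminal alkyne C–H.

Step 13
Reactants: 4 epoxy aldehyde; 17 diethyl [(2E)-3-cyano-2-methylprop-2-en-1-yl]phosphonate
Product: 18 epoxy C15 nitrile (2E,4E)-3-methyl-5-[(1S,6R)-2,2,6-trimethyl-7-oxabicyclo[4.1.0]heptan-1-yl]penta-2,4-dienenitrile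
Conditions: 17, NaH, THF, 0 °C; then 4, 0 → 23 °C
Reagents that add atoms: none
Why: Horner–Wadsworth–Emmons olefination of the non-enolisable epoxy aldehyde with the C5 nitrile phosphonate should give the (7'E) alkene with the (9'E) isomer as main product, the (9'Z) isomer being removed by chromatography, and the epoxide is inert to the base.

Step 14
Reactants: 18 epoxy C15 nitrile
Product: 20 epoxy C15 aldehyde (2E,4E)-3-methyl-5-[(1S,6R)-2,2,6-trimethyl-7-oxabicyclo[4.1.0]heptan-1-yl]penta-2,4-dienal, via N-(diisobutylalumanyl) aldimine 19 (not isolated)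
Conditions: i-Bu2AlH, CH2Cl2, −78 °C; then H2O on SiO2, 0 °C
Reagents that add atoms: water, O
Why: Partial reduction of a nitrile with i-Bu2AlH stops at the N-aluminio aldimine 19, which should hydrolyse to the aldehyde on work-up while the tetrasubstituted epoxide stays closed at −78 °C.

Step 15
Reactants: 20 epoxy C15 aldehyde; 17 diethyl [(2E)-3-cyano-2-methylprop-2-en-1-yl]phosphonate
Product: 21 (5R,6S)-5,6-epoxy-5,6-dihydroretinonitrile
Conditions: 17, NaH, THF, 0 °C; then 20, 0 → 23 °C
Reagents that add atoms: none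
Why: A second Horner–Wadsworth–Emmons olefination with the same C5 nitrile phosphonate should form C11'=C12' as the (E) alkene and bring in C13'=C14' mainly (E), the (13'Z) isomer being removed by chromatography.

Step 16
Reactants: 21 (5R,6S)-5,6-epoxy-5,6-dihydroretinonitrile
Product: 23 (5R,6S)-5,6-epoxy-5,6-dihydroretinal, via N-(diisobutylalumanyl) aldimine 22 (not isolated)
Conditions: i-Bu2AlH, CH2Cl2, −78 °C; then H2O on SiO2, 0 °C
Reagents that add atoms: water, O
Why: Partial nitrile reduction with i-Bu2AlH through the N-aluminio aldimine 22 should give the tetraenal without touching the epoxide or the polyene.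

Step 17
Reactants: 23 (5R,6S)-5,6-epoxy-5,6-dihydroretinal
Product: 24 (5R,8R)-5,8-epoxy-5,8-dihydroretinal
Conditions: HCl (cat.) in CHCl3, 0 °C, dark; aq. NaHCO3
Reagents that add atoms: none
Why: Acid-catalysed epoxide–furanoid rearrangement, long established for 5,6-epoxy retinoids and carotenoids: ionisation of the C6'–O bond gives a polyenyl cation that the C5' oxygen captures at C8' (five-membered ring, new C6'=C7' bond), so C5' keeps its (R) configuration while C8' forms as both epimers, of which the (8'R) aldehyde is separated by chromatography and the (8'S) one can be returned to the same acid, which is expected to interconvert the two through the cation.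

Step 18
Reactants: 24 (5R,8R)-5,8-epoxy-5,8-dihydroretinal
Product: 25 furanoid (5'R,8'R)-C21 tetraenyl iodide
Conditions: CrCl2, CHI3, THF, 0 °C, dark
Reagents that add atoms: iodoform, IC(I)I
Why: Takai iodo-olefination, in which divalent chromium turns iodoform into a geminal dichromium reagent that adds to the aldehyde and eliminates to the (E)-alkenyl iodide, is non-basic and non-protic and should leave the C8' stereocentre and the dihydrofuran untouched.

Step 19
Reactants: 16 silylated C18 trienyne; 26 trimethylaluminium; 25 furanoid C21 tetraenyl iodide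
Product: 29 5-O-triethylsilyl-6-O-trimethylsilyl ether of 30, via alkenyldimethylalane 27 (not isolated), via alkenylzinc chloride 28 (not isolated)
Conditions: 26 (3 equiv), Cp2ZrCl2 (0.3 equiv), ClCH2CH2Cl, 0 → 23 °C; volatiles removed in vacuo; THF, ZnCl2 (1.2 equiv); then 25, Pd(PPh3)4 (5 mol%), 23 °C, dark
Reagents that add atoms: none
Why: Cp2ZrCl2 and AlMe3 form a methylzirconium–aluminium species that adds CH3 and metal to the same face of the terminal C13≡C14 triple bond (zirconium-catalysed methylalumination), methyl to the internal C13 and aluminium to C14, giving the (13E)-alkenylalane 27. ZnCl2 takes the alkenyl group over as 28, zerovalent palladium inserts into the C15–I bond of 25, and transmetalation followed by reductive elimination joins C14 to C15 with retention at both alkenes (Negishi coupling). The closest known reaction type is the one-pot carboalumination and alkenyl–alkenyl coupling by which retinoid and carotenoid polyenes are assembled from conjugated enynes. No ring closes and no stereocentre forms, so the step only has to leave C5, C6, C5' and C8' untouched. It needs regioselectivity (methyl at C13, secured by the terminal, conjugated alkyne), 13E geometry (secured by syn addition) and chemoselectivity toward the acid-labile parts; the last is secured by silylating both tertiary hydroxyls of 16, so that no ionisable aluminium alkoxide forms at allylic C6, and by removing excess AlMe3 and changing to THF before the dihydrofuran iodide 25 is added.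

Step 20
Reactants: 29 bis-silyl ether
Product: 30 (5R,6S,5'R,8'R)-5',8'-epoxy-5,6,5',8'-tetrahydro-β,β-carotene-5,6-diol
Conditions: Bu4NF, THF, 0 → 23 °C, dark
Reagents that add atoms: none
Why: Fluoride-induced cleavage of both silyl ethers (desilylation) runs under mildly basic conditions, which should spare the acid-labile dihydrofuran, the tertiary allylic C6 hydroxyl and the polyene.

**Compound list**

1 | β-cyclocitral (2,6,6-trimethylcyclohex-1-ene-1-carbaldehyde) | CC1=C(C=O)C(C)(C)CCC1 | starting material
2 | β-cyclogeraniol [(2,6,6-trimethylcyclohex-1-en-1-yl)methanol] | CC1=C(CO)C(C)(C)CCC1 | intermediate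
3 | [(1R,6R)-2,2,6-trimethyl-7-oxabicyclo[4.1.0]heptan-1-yl]methanol | CC1(C)CCC[C@@]2(C)O[C@@]12CO | intermediate
4 | (1S,6R)-2,2,6-trimethyl-7-oxabicyclo[4.1.0]heptane-1-carbaldehyde | CC1(C)CCC[C@@]2(C)O[C@@]12C=O | intermediate
5 | (E)-hydrazone of 4 | CC1(C)CCC[C@@]2(C)O[C@@]12/C=N/N | intermediate
6 | (1R)-1,3,3-trimethyl-2-methylidenecyclohexan-1-ol | C[C@@]1(O)CCCC(C)(C)C1=C | intermediate
7 | triethyl{[(1R)-1,3,3-trimethyl-2-methylidenecyclohexyl]oxy}silane | C[C@@]1(O[Si](CC)(CC)CC)CCCC(C)(C)C1=C | intermediate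
8 | (6R)-2,2,6-trimethyl-6-[(triethylsilyl)oxy]cyclohexan-1-one | C[C@@]1(O[Si](CC)(CC)CC)CCCC(C)(C)C1=O | intermediate
9 | (E)-3-methylpent-2-en-4-yn-1-ol | C#C/C(C)=C/CO | starting material
10 | (1R,2R)-1-[(3E)-5-hydroxy-3-methylpent-3-en-1-yn-1-yl]-2,6,6-trimethyl-2-[(triethylsilyl)oxy]cyclohexan-1-ol (C6–OH cis to C5–OSiEt3) | OC/C=C(C)/C#C[C@]1(O)C(C)(C)CCC[C@@]1(C)O[Si](CC)(CC)CC | intermediate
11 | (1S,2R)-1-[(1E,3E)-5-hydroxy-3-methylpenta-1,3-dien-1-yl]-2,6,6-trimethyl-2-[(triethylsilyl)oxy]cyclohexan-1-ol | OC/C=C(C)/C=C/[C@]1(O)C(C)(C)CCC[C@@]1(C)O[Si](CC)(CC)CC | intermediate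
12 | (2E,4E)-5-{(1S,2R)-1-hydroxy-2,6,6-trimethyl-2-[(triethylsilyl)oxy]cyclohexyl}-3-methylpenta-2,4-dienal | O=C/C=C(C)/C=C/[C@]1(O)C(C)(C)CCC[C@@]1(C)O[Si](CC)(CC)CC | intermediate
13 | diethyl [3-(trimethylsilyl)prop-2-yn-1-yl]phosphonate | CCOP(=O)(CC#C[Si](C)(C)C)OCC | starting material
14 | (1S,2R)-2,6,6-trimethyl-1-[(1E,3E,5E)-3-methyl-8-(trimethylsilyl)octa-1,3,5-trien-7-yn-1-yl]-2-[(triethylsilyl)oxy]cyclohexan-1-ol | C[Si](C)(C)C#C/C=C/C=C(C)/C=C/[C@]1(O)C(C)(C)CCC[C@@]1(C)O[Si](CC)(CC)CC | intermediate
15 | (1S,2R)-2,6,6-trimethyl-1-[(1E,3E,5E)-3-methylocta-1,3,5-trien-7-yn-1-yl]-2-[(triethylsilyl)oxy]cyclohexan-1-ol | C#C/C=C/C=C(C)/C=C/[C@]1(O)C(C)(C)CCC[C@@]1(C)O[Si](CC)(CC)CC | intermediate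
16 | (5R,6S)-C18 trienyne (C1–C14), C5–OSiEt3 and C6–OSiMe3 | C#C/C=C/C=C(C)/C=C/[C@]1(O[Si](C)(C)C)C(C)(C)CCC[C@@]1(C)O[Si](CC)(CC)CC | intermediate
17 | diethyl [(2E)-3-cyano-2-methylprop-2-en-1-yl]phosphonate | CCOP(=O)(C/C(C)=C/C#N)OCC | starting material
18 | (2E,4E)-3-methyl-5-[(1S,6R)-2,2,6-trimethyl-7-oxabicyclo[4.1.0]heptan-1-yl]penta-2,4-dienenitrile | CC1(C)CCC[C@@]2(C)O[C@@]12/C=C/C(C)=C/C#N | intermediate
19 | N-(diisobutylalumanyl) aldimine from 18 | CC1(C)CCC[C@@]2(C)O[C@@]12/C=C/C(C)=C/C=N/[Al](CC(C)C)CC(C)C | intermediate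
20 | (2E,4E)-3-methyl-5-[(1S,6R)-2,2,6-trimethyl-7-oxabicyclo[4.1.0]heptan-1-yl]penta-2,4-dienal | CC1(C)CCC[C@@]2(C)O[C@@]12/C=C/C(C)=C/C=O | intermediate
21 | (5R,6S)-5,6-epoxy-5,6-dihydroretinonitrile (all-E) | CC1(C)CCC[C@@]2(C)O[C@@]12/C=C/C(C)=C/C=C/C(C)=C/C#N | intermediate
22 | N-(diisobutylalumanyl) aldimine from 21 | CC1(C)CCC[C@@]2(C)O[C@@]12/C=C/C(C)=C/C=C/C(C)=C/C=N/[Al](CC(C)C)CC(C)C | intermediate
23 | (5R,6S)-5,6-epoxy-5,6-dihydroretinal (all-E) | CC1(C)CCC[C@@]2(C)O[C@@]12/C=C/C(C)=C/C=C/C(C)=C/C=O | intermediate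
24 | (5R,8R)-5,8-epoxy-5,8-dihydroretinal; (2E,4E,6E)-3-methyl-7-[(2R,7aR)-4,4,7a-trimethyl-2,4,5,6,7,7a-hexahydro-1-benzofuran-2-yl]octa-2,4,6-trienal | O=C/C=C(C)/C=C/C=C(\C)[C@H]1C=C2C(C)(C)CCC[C@@]2(C)O1 | intermediate
25 | (2R,7aR)-2-[(2E,4E,6E,8E)-9-iodo-6-methylnona-2,4,6,8-tetraen-2-yl]-4,4,7a-trimethyl-2,4,5,6,7,7a-hexahydro-1-benzofuran (furanoid C21 iodide, iodine on C15) | I/C=C/C=C(C)/C=C/C=C(\C)[C@H]1C=C2C(C)(C)CCC[C@@]2(C)O1 | intermediate
26 | trimethylaluminium | C[Al](C)C | starting material
27 | (13E)-alkenyldimethylalane from 16 (Al on C14, new CH3 on C13) | C[Al](C)/C=C(C)/C=C/C=C(C)/C=C/[C@]1(O[Si](C)(C)C)C(C)(C)CCC[C@@]1(C)O[Si](CC)(CC)CC | intermediate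
28 | (13E)-alkenylzinc chloride from 27 | Cl[Zn]/C=C(C)/C=C/C=C(C)/C=C/[C@]1(O[Si](C)(C)C)C(C)(C)CCC[C@@]1(C)O[Si](CC)(CC)CC | intermediate
29 | 5-O-triethylsilyl-6-O-trimethylsilyl ether of 30 | CC(/C=C/C=C(C)/C=C/[C@]1(O[Si](C)(C)C)C(C)(C)CCC[C@@]1(C)O[Si](CC)(CC)CC)=C\C=C\C=C(C)\C=C\C=C(/C)[C@H]1C=C2C(C)(C)CCC[C@@]2(C)O1 | intermediate
30 | (5R,6S,5'R,8'R)-5',8'-epoxy-5,6,5',8'-tetrahydro-β,β-carotene-5,6-diol (all-E, cis-5,6-diol) | CC(/C=C/C=C(C)/C=C/[C@]1(O)C(C)(C)CCC[C@@]1(C)O)=C\C=C\C=C(C)\C=C\C=C(/C)[C@H]1C=C2C(C)(C)CCC[C@@]2(C)O1 | target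

**Count and risks**

Total step count: 20. Longest linear sequence: 14 steps (steps 1–12, 19 and 20).

Steps most likely to fail:

1. Step 19. Residual aluminium or zinc Lewis acid may ionise the allylic C6 silyl ether or open and epimerise the dihydrofuran of 25, or the alkenyl group may transfer sluggishly and be lost by protonation. The fallback keeps the methylalumination and the C14–C15 disconnection but keeps the furanoid half away from both metals. It sets out from 16 (as its alane 27) and from aldehyde 24, and comes back at 29. Alane 27 is quenched with I2 in THF at −30 °C, which should give with retention the (13E)-C19 alkenyl iodide F1. Aldehyde 24 is treated with 2-(dichloromethyl)-4,4,5,5-tetramethyl-1,3,2-dioxaborolane, CrCl2 and LiI in THF (Takai–Utimoto boron olefination) to give the furanoid (E)-alkenyl pinacol boronate F2 in place of the iodide. Suzuki–Miyaura coupling of F1 with F2 (Pd(PPh3)4, TlOEt, THF/H2O, 23 °C) then forms the same C14–C15 bond and gives 29.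

2. Step 17. The ring closure has no facial bias at C8', the polyenal may isomerise at its double bonds or decompose in acid, and the two C8' epimers may not separate. The fallback moves the ring closure one stage earlier, onto a substrate without a free aldehyde. It sets out from nitrile 21 and comes back at 24. Nitrile 21 is treated with the same catalytic HCl in CHCl3; from the epimer pair the (5R,8R)-furanoid nitrile F3 is separated by chromatography or crystallisation, the (8S) nitrile being returned to the acid. F3 is then reduced with i-Bu2AlH at −78 °C through its N-(diisobutylalumanyl) aldimine F4, which hydrolyses on work-up to 24.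

3. Step 4. The hydrazone may form an azine with a second aldehyde, and material may be lost when the diazene stage collapses, so the transposition could give a low mass return. The fallback reaches the same allylic alcohol by reductive elimination instead. It sets out from epoxy alcohol 3 and comes back at 6. Mesylation (MsCl, Et3N, CH2Cl2, 0 °C) gives the epoxy mesylate F5, Finkelstein exchange (NaI, 2-butanone, 70 °C) gives the epoxy iodide F6, and zinc dust in ethanol opens the epoxide by reductive β-elimination to give 6 with the C5–O bond intact.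

**Further compounds**

F1 | step 19 | (13E)-C19 alkenyl iodide (iodine on C14), C5–OSiEt3 and C6–OSiMe3 | I/C=C(C)/C=C/C=C(C)/C=C/[C@]1(O[Si](C)(C)C)C(C)(C)CCC[C@@]1(C)O[Si](CC)(CC)CC
F2 | step 19 | furanoid (5'R,8'R)-C21 (E)-alkenyl pinacol boronate (boron on C15) | CC1(C)OB(/C=C/C=C(C)/C=C/C=C(\C)[C@H]2C=C3C(C)(C)CCC[C@@]3(C)O2)OC1(C)C
F3 | step 17 | (5R,8R)-5,8-epoxy-5,8-dihydroretinonitrile | N#C/C=C(C)/C=C/C=C(\C)[C@H]1C=C2C(C)(C)CCC[C@@]2(C)O1
F4 | step 17 | N-(diisobutylalumanyl) aldimine from F3 | CC(C)C[Al](CC(C)C)/N=C/C=C(C)/C=C/C=C(\C)[C@H]1C=C2C(C)(C)CCC[C@@]2(C)O1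
F5 | step 4 | [(1R,6R)-2,2,6-trimethyl-7-oxabicyclo[4.1.0]heptan-1-yl]methyl methanesulfonate | CC1(C)CCC[C@@]2(C)O[C@@]12COS(C)(=O)=O
F6 | step 4 | (1S,6R)-1-(iodomethyl)-2,2,6-trimethyl-7-oxabicyclo[4.1.0]heptane | CC1(C)CCC[C@@]2(C)O[C@@]12CI
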